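## The problem

Target 28 is a dibenzo[b,f]oxepine whose central olefin C10=C11 is also the enol ether double bond of a 3,4-dihydro-2H-pyran. C10 carries ring B and the pyran oxygen; C11 carries ring A and the first of two ring methylenes leading to the quaternary pyran carbon. Ring A is a resorcinol unit: the oxygen ortho to C11 is the diaryl ether oxygen, and the oxygen para to C11 is a free phenol with a prenyl group beside it. Ring B has the ether oxygen ortho and a free phenol para to C10. There are two stereocentres, the quaternary ether carbon of the pyran and the epoxide methine. Two freely rotating methylenes separate them, so neither can steer the other, and the quaternary one requires that two CH2 chains be told apart. The trisubstituted epoxide, the enol ether conjugated to the p-hydroxyphenyl ring B, the o-prenylphenol and the free phenols exclude acid and oxidants late on, and the homoprenyl olefin must be epoxidised before the prenyl and enol ether double bonds exist. Read from its oxygen, the pyran is O–C(quaternary)–CH2–CH2–C11=C10–O. C10 is therefore at the carboxyl level and C11 is its α-carbon, so the ring is the doubly arylated enol form of a δ-lactone. The lactone oxygen sits on a carbon bearing one methyl and two CH2 chains, which is what Markovnikov attack of a carboxylate on a 1,1-disubstituted olefin gives when bromine takes the terminal carbon; the CH2Br group is the methyl in latent form.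

## Retrosynthesis

**Diaryl ether.** The O–C bond between the ring A oxygen ortho to C11 and the ring B carbon ortho to C10 is cut last, giving bromo-triphenol 27. This is the only oxepine bond that joins two flat, separately made arenes already held cis by the C10=C11 olefin; closing a C–C bond of the seven-membered ring instead would mean cyclising at a tetrasubstituted enol ether carbon. The forward step is a copper-mediated C–O coupling under basic conditions, in which only the ortho phenoxide can reach the bromide. 27 is the fluoride-deprotection product of tris-silyl ether 26, so that all phenols stay masked through the organometallic steps and no acid is needed at the end.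

**C10–ring B bond.** Cutting this bond in 26 gives ketene acetal triflate 25 and ring B boronate 21. The cut places ring B on the former carbonyl carbon and keeps its ortho bromide for the ring closure. The forward Suzuki coupling must choose the vinyl triflate over the hindered aryl bromide.

**C11–ring A bond.** Triflate 25 comes from α-aryl lactone 23 by enolate O-sulfonylation, and 23 from epoxy lactone 12 and ring A bromide 17 by enolate arylation. After this cut the whole diaryl olefin is seen to grow out of one lactone carbonyl and its α-carbon. 12 holds both stereocentres but no arene and no other olefin. The forward step must mono-arylate a lactone enolate with an electron-rich ortho-substituted bromide; the α-stereocentre formed is erased on triflation.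

**Epoxide.** The epoxide C–O bonds are removed from 12 to give homoprenyl lactone 11. This is the last point at which the side-chain olefin is the only olefin in the molecule, so the oxidation needs no chemoselectivity. The forward step is a reagent-controlled asymmetric epoxidation of a trisubstituted olefin. It must be run near neutral pH, because a δ-lactone is saponified by aqueous base.

**Side chain.** The olefin of 11 is cut to aldehyde 10, which goes back through alcohol 9 to silyl ether 8. Carrying the chain as a protected alcohol costs three routine steps. In return the key step sees only one olefin.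

**Latent methyl.** The methyl of 8 is traced to the bromomethyl group of 7. The C–O bond at the stereocentre is untouched in the forward radical reduction.

**Key disconnection.** The O–C(quaternary) bond of 7 is cut, with removal of bromine, to give achiral 5-methylidene acid 6. One catalytic step forms the pyran C–O bond, the lactone ring and the quaternary stereocentre. The catalyst must select one olefin face when the two substituents are both CH2 chains, which is the weak point. Three measures strengthen it from within:
- the bulky, weakly basic tert-butyldiphenylsilyl ether makes the spectator chain large and keeps its oxygen from opening the bromiranium ion 5-exo;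
- low temperature and a non-polar medium suppress the uncatalysed reaction;
- the epoxidation of step 9 turns any residual wrong enantiomer into a diastereomer of 12 that can be removed, so the enantiopurity of 12 should exceed that of 7.

**Acid 6.** The methylidene group of 6 is cut to keto acid 5, and the C5–C6 bond of 5 to glutaric anhydride 3 and Grignard reagent 4, made from bromide 2 and thus from bromo alcohol 1. This is three steps from commodity chemicals.

**Arenes.** Bromide 17 comes from symmetric dibromide 14 (from 13) by exchange of one bromine and prenylation; the symmetry removes any regiochemical question. Boronate 21 comes from iodide 19 (from 18) by selective iodine–magnesium exchange and borylation.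

## Roads not taken

**Alternative 1: phenoxide-driven ring expansion of a spiro-xanthene.**
- Cut: the C11–ring A bond together with the seven-membered ring. The oxepine is traced to a xanthene whose C9 is the spiro carbon of the pyran, with a mesylate on the neighbouring carbinol carbon (A2).
- Forward step: base frees the ring A phenoxide. Its para carbon displaces the mesylate to form a spiro-cyclopropane. The cyclopropane reopens with cleavage of the old ring A–spiro bond, and loss of the C11 proton gives the ring B silyl ether A1, one desilylation from 28.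
- Merits: C11–aryl bond, oxepine and enol ether form in one basic, metal-free step. The diaryl ether is fixed early, so no copper-mediated closure next to free phenols is needed. In this respect the road is better than the chosen plan.
- Weak points: A2 is a 9-alkoxy-9-alkylxanthene, a latent xanthylium ion, so a sulfonate next to it invites ionisation and fragmentation. The migrating bond must stand anti to the leaving group, so the relative configuration of the carbinol and the unsymmetrical spiro centre decides whether ring A or ring B migrates; two extra stereocentres must be controlled only to be destroyed. The quaternary ether stereocentre is not made by this step and would need a separate asymmetric step.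
- Comparison: the chosen plan settles its one difficult stereocentre first and creates no further stereocentre that matters. It pays for this with the late Ullmann closure.

**Alternative 2: Baeyer–Villiger insertion.**
- Cut: the O–C(quaternary) bond, by oxygen insertion into (S)-2-allyl-2-methylcyclopentanone A4.
- Forward step: peracid oxidation; the fully substituted carbon migrates with retention to give lactone A3, which would reach 11 in three steps (hydroboration, oxidation, Wittig).
- Merits: the stereocentre is set as an all-carbon centre by an asymmetric allylic alkylation that distinguishes methyl from allyl, a far larger difference than that between the two CH2 chains of 6. Migratory aptitude and retention are dependable. The length to 11 is about the same. For enantiocontrol this road is probably the safer one.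
- Weak points: the peracid must spare the allyl olefin. The alkylation needs palladium, a chiral ligand and a substrate that takes extra steps, and five-membered ketones are the less selective class for it. Everything after 11 would be unchanged.
- Comparison: the chosen plan forms C–O bond and stereocentre in one organocatalytic step from an acyclic acid three steps from bulk chemicals, and step 9 purifies the outcome of step 4. If the key step could be exchanged, this would be the first replacement.

**Alternative 3: palladium anti-oxyarylation of a ring B alkynol.**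
- Cut: the O–C10 and C11–ring A bonds, across the alkyne of tertiary alkynol A6.
- Forward step: the arylpalladium species from ring A iodide A7 activates the alkyne, the tertiary alkoxide attacks the ring B-bearing carbon 6-endo-dig, and reductive elimination gives A5 with the aryl groups cis and the ring A bromide intact.
- Merits: pyran, enol ether and C11–aryl bond form in one convergent step that replaces steps 14–16 of the chosen route. In endgame step economy this road is better.
- Weak points: the nucleophile is a hindered tertiary alkoxide, and 5-exo closure onto the other alkyne carbon is disfavoured only by the electronic bias of ring B. A5 still needs the diaryl ether closure, now after one of three identical silyl ethers has been unmasked selectively. The stereogenic carbinol of A6 must come from an independent asymmetric synthesis, so the step uses the quaternary centre without making it.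
- Comparison: A6 could be derived from 8 or 11, so this is best seen as another endgame for the same lactone. The chosen plan prefers three individually well-known couplings to one less-tested cascade.

Key step: step 4

Assumption: 4,6-dibromoresorcinol and 3-bromo-4-iodophenol are bought as such, and the antipode of the Shi ketone (made from L-sorbose) is treated as a reagent.

## Route

Step 1
Reactants: 1 3-bromopropan-1-ol
Product: 2 (3-bromopropoxy)(tert-butyl)diphenylsilane
Conditions: TBDPSCl, imidazole, CH2Cl2, 0 °C to rt
Reagents that add atoms: tert-butyl(chloro)diphenylsilane, CC(C)(C)[Si](Cl)(c1ccccc1)c1ccccc1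
Why: Standard silylation of a primary alcohol; the bulky, weakly basic silyl ether survives Grignard formation, Wittig base and tin hydride and is the ether least able to take part in the later bromiranium opening.

Step 2
Reactants: 2 (3-bromopropoxy)(tert-butyl)diphenylsilane; 3 glutaric anhydride
Product: 5 8-(tert-butyldiphenylsilyloxy)-5-oxooctanoic acid, via Grignard reagent 4 (not isolated)
Conditions: Mg, I2 (cat.), THF, 40 °C; then added to 3 (2 equiv), THF, –78 to –30 °C; 1 M HCl, 0 °C
Reagents that add atoms: none
Why: Grignard opening of a cyclic anhydride to a keto acid; inverse addition to excess anhydride at low temperature keeps the magnesium keto-carboxylate from taking up a second equivalent.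

Step 3
Reactants: 5 8-(tert-butyldiphenylsilyloxy)-5-oxooctanoic acid
Product: 6 8-(tert-butyldiphenylsilyloxy)-5-methylideneoctanoic acid
Conditions: Ph3PCH3Br (2.5 equiv), KOt-Bu (3.5 equiv), THF, 0 °C to rt; 1 M HCl, 0 °C
Reagents that add atoms: methyltriphenylphosphonium bromide, [Br-].C[P+](c1ccccc1)(c1ccccc1)c1ccccc1
Why: Wittig methylenation of the keto carboxylate with excess ylide, the usual entry to 5-substituted hex-5-enoic acids; the carboxylate is inert to the ylide and is re-protonated on work-up.

Step 4
Reactants: 6 8-(tert-butyldiphenylsilyloxy)-5-methylideneoctanoic acid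
Product: 7 (6S)-6-(bromomethyl)-6-[3-(tert-butyldiphenylsilyloxy)propyl]oxan-2-one
Conditions: NBS (1.1 equiv), quinidine-derived 9-O-(N-arylthiocarbamoyl) amino-thiocarbamate catalyst (10 mol%), CHCl3/toluene 1:2, –78 °C, dark
Reagents that add atoms: N-bromosuccinimide, O=C1CCC(=O)N1Br
Why: The quinuclidine nitrogen of the bifunctional catalyst deprotonates and ion-pairs with acid 6 while the thiocarbamate sulfur takes up electrophilic bromine from NBS, so that bromine is passed to one face of the 1,1-disubstituted olefin inside a chiral ion pair. The carboxylate then opens the bromiranium ion at its fully substituted carbon, which forms the O–C(quaternary) bond and the lactone and leaves bromine on the former =CH2 carbon. The closest known reaction type is the organocatalytic enantioselective bromolactonisation of 4-substituted pent-4-enoic and 5-substituted hex-5-enoic acids. The oxan-2-one ring closes in the 6-exo mode (exo opening of the three-membered bromiranium ion, 6-exo-tet); the 7-endo alternative would require attack at the primary carbon and is disfavoured electronically and by ring size. The one new stereocentre, C6, is controlled by the catalyst alone through its choice of olefin face, as the substrate has no stereogenic element. The step needs face selectivity between two CH2 chains and chemoselectivity for the carboxylate over the silyl ether oxygen, which could open the same ion 5-exo; the anionic catalyst-held carboxylate, the bulk and low basicity of the silyl ether, the low temperature and the non-polar medium are relied on for both. No second olefin is present, so bromine has only one site of attack. The sense of induction is to be matched to (S)-7 by choosing between the quinidine- and the quinine-derived catalyst.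

Step 5
Reactants: 7 (6S)-6-(bromomethyl)-6-[3-(tert-butyldiphenylsilyloxy)propyl]oxan-2-one
Product: 8 (6S)-6-[3-(tert-butyldiphenylsilyloxy)propyl]-6-methyloxan-2-one
Conditions: Bu3SnH (1.5 equiv, 0.3 M), Et3B (0.2 equiv), air, toluene, 0 °C to rt
Reagents that add atoms: none
Why: Radical chain reduction of a primary alkyl bromide; high tin hydride concentration and low temperature let hydrogen transfer outrun the 1,2-acyloxy shift open to the β-(acyloxy)alkyl radical, and no bond at the stereocentre is broken, so its configuration is kept.

Step 6
Reactants: 8 (6S)-6-[3-(tert-butyldiphenylsilyloxy)propyl]-6-methyloxan-2-one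
Product: 9 (6S)-6-(3-hydroxypropyl)-6-methyloxan-2-one
Conditions: Bu4NF, AcOH (1:1), THF, rt
Reagents that add atoms: none
Why: Fluoride cleavage of the silyl ether, buffered so that the lactone is not opened; the freed primary alcohol cannot translactonise because that would require a nine-membered ring.

Step 7
Reactants: 9 (6S)-6-(3-hydroxypropyl)-6-methyloxan-2-one
Product: 10 3-[(2S)-2-methyl-6-oxooxan-2-yl]propanal
Conditions: Dess–Martin periodinane, NaHCO3, CH2Cl2, 0 °C to rt
Reagents that add atoms: none
Why: Dess–Martin oxidation of a primary alcohol to the aldehyde under buffered, non-epimerising conditions; the lactone is inert.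

Step 8
Reactants: 10 3-[(2S)-2-methyl-6-oxooxan-2-yl]propanal
Product: 11 (6S)-6-methyl-6-(4-methylpent-3-en-1-yl)oxan-2-one
Conditions: i-PrPPh3I, n-BuLi, THF, 0 °C; then 10, –78 to 0 °C
Reagents that add atoms: isopropyltriphenylphosphonium iodide, [I-].CC(C)[P+](c1ccccc1)(c1ccccc1)c1ccccc1
Why: Wittig olefination with an unstabilised ylide, which takes the aldehyde far faster than the lactone at –78 °C; the new olefin bears two methyl groups, so no geometry has to be controlled.

Step 9
Reactants: 11 (6S)-6-methyl-6-(4-methylpent-3-en-1-yl)oxan-2-one
Product: 12 (6S)-6-{2-[(2S)-3,3-dimethyloxiran-2-yl]ethyl}-6-methyloxan-2-one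
Conditions: ent-Shi ketone (1,2:4,5-di-O-isopropylidene-β-L-erythro-2,3-hexodiulo-2,6-pyranose, 1–3 equiv), Oxone (2KHSO5·KHSO4·K2SO4), NaHCO3, MeCN/aq. Na2EDTA, pH 7–8, 0 °C
Reagents that add atoms: potassium peroxymonosulfate (active component of Oxone), [K+].[O-]S(=O)(=O)OO
Why: Shi asymmetric epoxidation; the chiral dioxirane attacks the only olefin through the spiro transition state, and the L-series ketone is taken because the D-fructose-derived one gives the (R)-epoxide from 2-methylalk-2-enes, so the new centre is reagent-controlled and independent of C6. The near-neutral protocol with stoichiometric ketone is used because a δ-lactone would be saponified at the pH of the catalytic variant. Any (6R)-lactone carried over from step 4 becomes a diastereomer here and is to be removed by chromatography.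

Step 10
Reactants: 13 4,6-dibromobenzene-1,3-diol
Product: 14 1,5-dibromo-2,4-bis(tert-butyldimethylsilyloxy)benzene
Conditions: TBSCl (2.4 equiv), imidazole, DMF, rt
Reagents that add atoms: tert-butyl(chloro)dimethylsilane, CC(C)(C)[Si](C)(C)Cl
Why: Standard silylation of both phenols; the product is symmetric, so the next step has no regiochemical choice.

Step 11
Reactants: 14 1,5-dibromo-2,4-bis(tert-butyldimethylsilyloxy)benzene
Product: 17 1-bromo-2,4-bis(tert-butyldimethylsilyloxy)-5-(3-methylbut-2-en-1-yl)benzene, via aryllithium 15 (not isolated), via arylcopper 16 (not isolated)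
Conditions: n-BuLi (1.05 equiv), THF, –78 °C; CuBr·SMe2 (1.1 equiv), –78 °C; prenyl bromide, –78 to 0 °C
Reagents that add atoms: 1-bromo-3-methylbut-2-ene, CC(C)=CCBr
Why: Bromine–lithium exchange at one of two equivalent bromides (the second is much slower once the ring is anionic), transmetalation to copper at –78 °C before the ortho-lithiated silyl ether can undergo silyl migration, and allylic substitution of prenyl bromide at its primary carbon.

Step 12
Reactants: 18 3-bromo-4-iodophenol
Product: 19 (3-bromo-4-iodophenoxy)tri(propan-2-yl)silane
Conditions: TIPSCl, imidazole, DMF, rt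
Reagents that add atoms: chlorotri(propan-2-yl)silane, CC(C)[Si](Cl)(C(C)C)C(C)C
Why: Standard phenol silylation; the triisopropylsilyl ether is chosen because it withstands the aqueous base of the Suzuki step.

Step 13
Reactants: 19 (3-bromo-4-iodophenoxy)tri(propan-2-yl)silane
Product: 21 2-[2-bromo-4-(triisopropylsilyloxy)phenyl]-4,4,5,5-tetramethyl-1,3,2-dioxaborolane, via arylmagnesium chloride 20 (not isolated)
Conditions: i-PrMgCl·LiCl, THF, –40 °C; i-PrOBpin, –40 °C to rt; aq. NH4Cl
Reagents that add atoms: 2-isopropoxy-4,4,5,5-tetramethyl-1,3,2-dioxaborolane, CC(C)OB1OC(C)(C)C(C)(C)O1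
Why: Iodine–magnesium exchange is far faster than bromine–magnesium exchange, and the ortho-bromoaryl Grignard reagent is stable at –40 °C; borylation with the alkoxyboronate gives the pinacol ester with the bromide in place.

Step 14
Reactants: 12 (6S)-6-{2-[(2S)-3,3-dimethyloxiran-2-yl]ethyl}-6-methyloxan-2-one; 17 1-bromo-2,4-bis(tert-butyldimethylsilyloxy)-5-(3-methylbut-2-en-1-yl)benzene
Product: 23 (6S)-3-[2,4-bis(tert-butyldimethylsilyloxy)-5-(3-methylbut-2-en-1-yl)phenyl]-6-{2-[(2S)-3,3-dimethyloxiran-2-yl]ethyl}-6-methyloxan-2-one (both C3 epimers), via lithium enolate 22 (not isolated)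
Conditions: LiN(SiMe3)2 (2.2 equiv), toluene, –78 °C; then 17 (1.2 equiv), Pd(dba)2 (5 mol%), P(t-Bu)3 (5 mol%), –78 °C to rt
Reagents that add atoms: none
Why: Palladium-catalysed α-arylation of an ester enolate; the lactone is a tert-alkyl ester and should resist Claisen self-condensation like the tert-butyl esters for which the reaction is best established, and the ortho-silyloxy group blocks a second arylation. The new α-stereocentre is of no consequence because the next step flattens it.

Step 15
Reactants: 23 (6S)-3-[2,4-bis(tert-butyldimethylsilyloxy)-5-(3-methylbut-2-en-1-yl)phenyl]-6-{2-[(2S)-3,3-dimethyloxiran-2-yl]ethyl}-6-methyloxan-2-one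
Product: 25 (2S)-5-[2,4-bis(tert-butyldimethylsilyloxy)-5-(3-methylbut-2-en-1-yl)phenyl]-2-{2-[(2S)-3,3-dimethyloxiran-2-yl]ethyl}-2-methyl-3,4-dihydro-2H-pyran-6-yl trifluoromethanesulfonate, via potassium enolate 24 (not isolated)
Conditions: KN(SiMe3)2, THF, –78 °C; PhNTf2, –78 to –20 °C; filtration through Et3N-treated silica
Reagents that add atoms: N-phenylbis(trifluoromethanesulfonimide), O=S(=O)(N(c1ccccc1)S(=O)(=O)C(F)(F)F)C(F)(F)F
Why: O-Sulfonylation of the aryl-conjugated lactone enolate gives the ketene acetal triflate (enol triflate formation); only one enolate can form and the ring fixes the olefin geometry. The triflate is used at once.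

Step 16
Reactants: 25 (2S)-5-[2,4-bis(tert-butyldimethylsilyloxy)-5-(3-methylbut-2-en-1-yl)phenyl]-2-{2-[(2S)-3,3-dimethyloxiran-2-yl]ethyl}-2-methyl-3,4-dihydro-2H-pyran-6-yl trifluoromethanesulfonate; 21 2-[2-bromo-4-(triisopropylsilyloxy)phenyl]-4,4,5,5-tetramethyl-1,3,2-dioxaborolane
Product: 26 (2S)-5-[2,4-bis(tert-butyldimethylsilyloxy)-5-(3-methylbut-2-en-1-yl)phenyl]-6-[2-bromo-4-(triisopropylsilyloxy)phenyl]-2-{2-[(2S)-3,3-dimethyloxiran-2-yl]ethyl}-2-methyl-3,4-dihydro-2H-pyran
Conditions: 21 (1.3 equiv), Pd(PPh3)4 (5 mol%), K3PO4, dioxane/H2O 10:1, 50 °C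
Reagents that add atoms: none
Why: Suzuki–Miyaura coupling; zerovalent palladium inserts into the C–OTf bond of the ketene acetal triflate faster than into the hindered aryl bromide ortho to boron, so the bromide is kept for the ring closure, and the endocyclic olefin holds the two aryl groups cis. Partial loss of a phenolic silyl group here would be harmless, since the next step removes all three.

Step 17
Reactants: 26 (2S)-5-[2,4-bis(tert-butyldimethylsilyloxy)-5-(3-methylbut-2-en-1-yl)phenyl]-6-[2-bromo-4-(triisopropylsilyloxy)phenyl]-2-{2-[(2S)-3,3-dimethyloxiran-2-yl]ethyl}-2-methyl-3,4-dihydro-2H-pyran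
Product: 27 4-[(2S)-6-(2-bromo-4-hydroxyphenyl)-2-{2-[(2S)-3,3-dimethyloxiran-2-yl]ethyl}-2-methyl-3,4-dihydro-2H-pyran-5-yl]-6-(3-methylbut-2-en-1-yl)benzene-1,3-diol
Conditions: Bu4NF (3.5 equiv), THF, 0 °C, argon; pH 7 phosphate buffer
Reagents that add atoms: none
Why: Fluoride cleavage of the three phenolic silyl ethers, the most fluoride-labile class, under basic conditions that leave epoxide, enol ether, prenyl group and aryl bromide alone; the neutral work-up avoids acid-induced addition of the ortho phenol to the enol ether.

Step 18
Reactants: 27 4-[(2S)-6-(2-bromo-4-hydroxyphenyl)-2-{2-[(2S)-3,3-dimethyloxiran-2-yl]ethyl}-2-methyl-3,4-dihydro-2H-pyran-5-yl]-6-(3-methylbut-2-en-1-yl)benzene-1,3-diol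
Product: 28 target, the pyrano-fused dibenzo[b,f]oxepine with (S) quaternary pyran carbon and (S) epoxide
Conditions: CuI (20 mol%), N,N-dimethylglycine (40 mol%), Cs2CO3 (4 equiv), dioxane/DMF, 5 mM, 90 °C, argon
Reagents that add atoms: none
Why: Intramolecular Ullmann diaryl ether synthesis; only the phenoxide ortho to C11 can reach the ring B bromide, which the cis olefin holds next to it, so the oxepine should close in preference to intermolecular coupling of the two remote phenoxides at high dilution. The conditions are basic and non-oxidising under argon, which epoxide, enol ether and prenyl group tolerate.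

## Compound list

1 | 3-bromopropan-1-ol | OCCCBr | starting material
2 | (3-bromopropoxy)(tert-butyl)diphenylsilane | BrCCCO[Si](c1ccccc1)(c1ccccc1)C(C)(C)C | intermediate
3 | glutaric anhydride (oxane-2,6-dione) | O=C1CCCC(=O)O1 | starting material
4 | [3-(tert-butyldiphenylsilyloxy)propyl]magnesium bromide (not isolated) | Br[Mg]CCCO[Si](c1ccccc1)(c1ccccc1)C(C)(C)C | intermediate
5 | 8-(tert-butyldiphenylsilyloxy)-5-oxooctanoic acid | OC(=O)CCCC(=O)CCCO[Si](c1ccccc1)(c1ccccc1)C(C)(C)C | intermediate
6 | 8-(tert-butyldiphenylsilyloxy)-5-methylideneoctanoic acid | OC(=O)CCCC(=C)CCCO[Si](c1ccccc1)(c1ccccc1)C(C)(C)C | intermediate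
7 | (6S)-6-(bromomethyl)-6-[3-(tert-butyldiphenylsilyloxy)propyl]oxan-2-one | O=C1CCC[C@@](CBr)(CCCO[Si](c2ccccc2)(c2ccccc2)C(C)(C)C)O1 | intermediate
8 | (6S)-6-[3-(tert-butyldiphenylsilyloxy)propyl]-6-methyloxan-2-one | O=C1CCC[C@@](C)(CCCO[Si](c2ccccc2)(c2ccccc2)C(C)(C)C)O1 | intermediate
9 | (6S)-6-(3-hydroxypropyl)-6-methyloxan-2-one | O=C1CCC[C@@](C)(CCCO)O1 | intermediate
10 | 3-[(2S)-2-methyl-6-oxooxan-2-yl]propanal | O=C1CCC[C@@](C)(CCC=O)O1 | intermediate
11 | (6S)-6-methyl-6-(4-methylpent-3-en-1-yl)oxan-2-one | O=C1CCC[C@@](C)(CCC=C(C)C)O1 | intermediate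
12 | (6S)-6-{2-[(2S)-3,3-dimethyloxiran-2-yl]ethyl}-6-methyloxan-2-one | O=C1CCC[C@@](C)(CC[C@@H]2OC2(C)C)O1 | intermediate
13 | 4,6-dibromobenzene-1,3-diol (4,6-dibromoresorcinol) | Oc1cc(O)c(Br)cc1Br | starting material
14 | 1,5-dibromo-2,4-bis(tert-butyldimethylsilyloxy)benzene | CC(C)(C)[Si](C)(C)Oc1cc(O[Si](C)(C)C(C)(C)C)c(Br)cc1Br | intermediate
15 | [5-bromo-2,4-bis(tert-butyldimethylsilyloxy)phenyl]lithium (not isolated) | [Li]c1cc(Br)c(O[Si](C)(C)C(C)(C)C)cc1O[Si](C)(C)C(C)(C)C | intermediate
16 | [5-bromo-2,4-bis(tert-butyldimethylsilyloxy)phenyl]copper (not isolated) | [Cu]c1cc(Br)c(O[Si](C)(C)C(C)(C)C)cc1O[Si](C)(C)C(C)(C)C | intermediate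
17 | 1-bromo-2,4-bis(tert-butyldimethylsilyloxy)-5-(3-methylbut-2-en-1-yl)benzene | CC(C)=CCc1cc(Br)c(O[Si](C)(C)C(C)(C)C)cc1O[Si](C)(C)C(C)(C)C | intermediate
18 | 3-bromo-4-iodophenol | Oc1ccc(I)c(Br)c1 | starting material
19 | (3-bromo-4-iodophenoxy)tri(propan-2-yl)silane | CC(C)[Si](Oc1ccc(I)c(Br)c1)(C(C)C)C(C)C | intermediate
20 | [2-bromo-4-(triisopropylsilyloxy)phenyl]magnesium chloride (not isolated) | Cl[Mg]c1ccc(O[Si](C(C)C)(C(C)C)C(C)C)cc1Br | intermediate
21 | 2-[2-bromo-4-(triisopropylsilyloxy)phenyl]-4,4,5,5-tetramethyl-1,3,2-dioxaborolane | CC(C)[Si](Oc1ccc(B2OC(C)(C)C(C)(C)O2)c(Br)c1)(C(C)C)C(C)C | intermediate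
22 | lithium enolate of 12 (not isolated) | [Li]OC1=CCC[C@@](C)(CC[C@@H]2OC2(C)C)O1 | intermediate
23 | (6S)-3-[2,4-bis(tert-butyldimethylsilyloxy)-5-(3-methylbut-2-en-1-yl)phenyl]-6-{2-[(2S)-3,3-dimethyloxiran-2-yl]ethyl}-6-methyloxan-2-one, both C3 epimers | O=C1C(c2cc(CC=C(C)C)c(O[Si](C)(C)C(C)(C)C)cc2O[Si](C)(C)C(C)(C)C)CC[C@@](C)(CC[C@@H]3OC3(C)C)O1 | intermediate
24 | potassium enolate of 23 (not isolated) | [K]OC1=C(c2cc(CC=C(C)C)c(O[Si](C)(C)C(C)(C)C)cc2O[Si](C)(C)C(C)(C)C)CC[C@@](C)(CC[C@@H]3OC3(C)C)O1 | intermediate
25 | (2S)-5-[2,4-bis(tert-butyldimethylsilyloxy)-5-(3-methylbut-2-en-1-yl)phenyl]-2-{2-[(2S)-3,3-dimethyloxiran-2-yl]ethyl}-2-methyl-3,4-dihydro-2H-pyran-6-yl trifluoromethanesulfonate | O=S(=O)(OC1=C(c2cc(CC=C(C)C)c(O[Si](C)(C)C(C)(C)C)cc2O[Si](C)(C)C(C)(C)C)CC[C@@](C)(CC[C@@H]3OC3(C)C)O1)C(F)(F)F | intermediate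
26 | (2S)-5-[2,4-bis(tert-butyldimethylsilyloxy)-5-(3-methylbut-2-en-1-yl)phenyl]-6-[2-bromo-4-(triisopropylsilyloxy)phenyl]-2-{2-[(2S)-3,3-dimethyloxiran-2-yl]ethyl}-2-methyl-3,4-dihydro-2H-pyran | Brc1cc(O[Si](C(C)C)(C(C)C)C(C)C)ccc1C1=C(c2cc(CC=C(C)C)c(O[Si](C)(C)C(C)(C)C)cc2O[Si](C)(C)C(C)(C)C)CC[C@@](C)(CC[C@@H]3OC3(C)C)O1 | intermediate
27 | 4-[(2S)-6-(2-bromo-4-hydroxyphenyl)-2-{2-[(2S)-3,3-dimethyloxiran-2-yl]ethyl}-2-methyl-3,4-dihydro-2H-pyran-5-yl]-6-(3-methylbut-2-en-1-yl)benzene-1,3-diol | Brc1cc(O)ccc1C1=C(c2cc(CC=C(C)C)c(O)cc2O)CC[C@@](C)(CC[C@@H]3OC3(C)C)O1 | intermediate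
28 | target: (2S)-2-{2-[(2S)-3,3-dimethyloxiran-2-yl]ethyl}-2-methyl-3,4-dihydro-2H-pyran fused through C5=C6 to the 10,11-bond of a dibenzo[b,f]oxepine; ring A (on C11) with OH para to C11 and prenyl ortho to that OH; ring B (on C10) with OH para to C10 | CC(C)=CCc1cc2c(cc1O)Oc1cc(O)ccc1C1=C2CC[C@@](C)(CC[C@@H]2OC2(C)C)O1 | target

## Step count and least certain steps

Total: 18 steps. Longest linear sequence: 14 steps (steps 1–9 and 14–18); the ring A branch (steps 10–11) joins at step 14 and the ring B branch (steps 12–13) at step 16.

**Step 4 (key step).** The most likely failure is weak facial discrimination, because the catalyst must tell two CH2 chains apart, together with leakage through the uncatalysed pathway. A moderate result can still be carried forward, since step 9 converts the wrong enantiomer into a separable diastereomer. Fallback: from 6, bromolactonisation with NBS alone (NaHCO3, CH2Cl2) gives racemic bromolactone F1, which is resolved by preparative chromatography on a chiral stationary phase (the diphenylsilyl chromophore helps detection). The (S)-enantiomer is 7, where the route is rejoined.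

**Step 14.** Slow oxidative addition of the electron-rich, ortho-substituted bromide may leave the lactone enolate time to decompose by self-condensation, and reductive elimination at the hindered centre may stall. Fallback: the order of the two aryl–carbon bonds is reversed. From 12, KN(SiMe3)2 and PhNTf2 give ketene acetal triflate F2. Suzuki coupling of F2 with 21 gives the 6-aryl dihydropyran F3. N-Iodosuccinimide and NaHCO3 iodinate the nucleophilic β-carbon of the enol ether, and loss of the proton gives vinyl iodide F4. Bromide 17 is converted (n-BuLi, then i-PrOBpin) to the ring A boronate F5. Suzuki coupling of F4 with F5, the vinyl iodide reacting ahead of the aryl bromide, returns to 26.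

**Step 18.** The two spectator phenoxides may undergo intermolecular etherification, the electron-rich triphenolate may degrade oxidatively, or a phenoxide may open the epoxide at 90 °C. Fallback: from 26, the two tert-butyldimethylsilyl ethers are cleaved selectively (Cs2CO3, DMF/H2O, rt) to give the ring B silyl-protected diphenol F6. The same copper-mediated closure then gives the ring B triisopropylsilyl ether F7 (the compound also reached in alternative 1), with only one hindered spectator phenol present. Bu4NF at 0 °C returns to 28.

**Step 9.** The lactone may be saponified in the aqueous medium, and turnover is low at near-neutral pH. Fallback: from 11, deliberate saponification (LiOH, THF/H2O) gives lithium hydroxy carboxylate F8. F8 is epoxidised with catalytic ent-Shi ketone at pH 10.5 to give epoxy carboxylate F9. Relactonisation with EDC·HCl and DMAP in CH2Cl2 returns to 12.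

**Step 5.** The β-(acyloxy)alkyl radical may undergo the 1,2-acyloxy shift, which would expand the ring, before it is reduced. Fallback: a polar route from 7. LiEt3BH (THF, 0 °C) reduces the lactone, and the tertiary alkoxide closes onto the bromomethyl group to give epoxy alcohol F10. The same hydride opens F10 at its CH2 terminus to give diol F11. TEMPO with PhI(OAc)2 oxidises the primary alcohol through the lactol and returns to 8. The C–O bond at the stereocentre is never broken.

## Further compounds

F1 | step 4 | racemic 6-(bromomethyl)-6-[3-(tert-butyldiphenylsilyloxy)propyl]oxan-2-one | O=C1CCCC(CBr)(CCCO[Si](c2ccccc2)(c2ccccc2)C(C)(C)C)O1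
F2 | step 14 | (2S)-2-{2-[(2S)-3,3-dimethyloxiran-2-yl]ethyl}-2-methyl-3,4-dihydro-2H-pyran-6-yl trifluoromethanesulfonate | O=S(=O)(OC1=CCC[C@@](C)(CC[C@@H]2OC2(C)C)O1)C(F)(F)F
F3 | step 14 | (2S)-6-[2-bromo-4-(triisopropylsilyloxy)phenyl]-2-{2-[(2S)-3,3-dimethyloxiran-2-yl]ethyl}-2-methyl-3,4-dihydro-2H-pyran | Brc1cc(O[Si](C(C)C)(C(C)C)C(C)C)ccc1C1=CCC[C@@](C)(CC[C@@H]2OC2(C)C)O1
F4 | step 14 | (2R)-6-[2-bromo-4-(triisopropylsilyloxy)phenyl]-2-{2-[(2S)-3,3-dimethyloxiran-2-yl]ethyl}-5-iodo-2-methyl-3,4-dihydro-2H-pyran | Brc1cc(O[Si](C(C)C)(C(C)C)C(C)C)ccc1C1=C(I)CC[C@@](C)(CC[C@@H]2OC2(C)C)O1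
F5 | step 14 | 2-[2,4-bis(tert-butyldimethylsilyloxy)-5-(3-methylbut-2-en-1-yl)phenyl]-4,4,5,5-tetramethyl-1,3,2-dioxaborolane | CC(C)=CCc1cc(B2OC(C)(C)C(C)(C)O2)c(O[Si](C)(C)C(C)(C)C)cc1O[Si](C)(C)C(C)(C)C
F6 | step 18 | 4-[(2S)-6-[2-bromo-4-(triisopropylsilyloxy)phenyl]-2-{2-[(2S)-3,3-dimethyloxiran-2-yl]ethyl}-2-methyl-3,4-dihydro-2H-pyran-5-yl]-6-(3-methylbut-2-en-1-yl)benzene-1,3-diol | Brc1cc(O[Si](C(C)C)(C(C)C)C(C)C)ccc1C1=C(c2cc(CC=C(C)C)c(O)cc2O)CC[C@@](C)(CC[C@@H]3OC3(C)C)O1
F7 | step 18 | ring B triisopropylsilyl ether of 28 | CC(C)=CCc1cc2c(cc1O)Oc1cc(O[Si](C(C)C)(C(C)C)C(C)C)ccc1C1=C2CC[C@@](C)(CC[C@@H]2OC2(C)C)O1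
F8 | step 9 | lithium (5S)-5-hydroxy-5,9-dimethyldec-8-enoate | [Li+].[O-]C(=O)CCC[C@](C)(O)CCC=C(C)C
F9 | step 9 | lithium (5S)-7-[(2S)-3,3-dimethyloxiran-2-yl]-5-hydroxy-5-methylheptanoate | [Li+].[O-]C(=O)CCC[C@](C)(O)CC[C@@H]1OC1(C)C
F10 | step 5 | 4-[(2S)-2-[3-(tert-butyldiphenylsilyloxy)propyl]oxiran-2-yl]butan-1-ol | OCCCC[C@@]1(CCCO[Si](c2ccccc2)(c2ccccc2)C(C)(C)C)OC1
F11 | step 5 | (5S)-8-(tert-butyldiphenylsilyloxy)-5-methyloctane-1,5-diol | OCCCC[C@](C)(O)CCCO[Si](c1ccccc1)(c1ccccc1)C(C)(C)C
A1 | alternative 1 | ring B triisopropylsilyl ether of 28, product of the ring expansion | CC(C)=CCc1cc2c(cc1O)Oc1cc(O[Si](C(C)C)(C(C)C)C(C)C)ccc1C1=C2CC[C@@](C)(CC[C@@H]2OC2(C)C)O1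
A2 | alternative 1 | spiro[oxane-2,9'-xanthene] 3-mesylate carrying the ring A phenol, the prenyl group, the ring B silyl ether and the (R,S) side chain | CC(C)=CCc1cc2c(cc1O)Oc1cc(O[Si](C(C)C)(C(C)C)C(C)C)ccc1C21O[C@](C)(CC[C@@H]3OC3(C)C)CCC1OS(C)(=O)=O
A3 | alternative 2 | (6S)-6-methyl-6-(prop-2-en-1-yl)oxan-2-one | O=C1CCC[C@@](C)(CC=C)O1
A4 | alternative 2 | (2S)-2-methyl-2-(prop-2-en-1-yl)cyclopentan-1-one | O=C1CCC[C@@]1(C)CC=C
A5 | alternative 3 | 5-(ring A)-6-(ring B)-3,4-dihydro-2H-pyran with ring A bromide retained, product of the oxyarylation | CC(C)=CCc1cc(c(Br)cc1O[Si](C(C)C)(C(C)C)C(C)C)C1=C(c2ccc(O[Si](C(C)C)(C(C)C)C(C)C)cc2O[Si](C(C)C)(C(C)C)C(C)C)O[C@](C)(CC[C@@H]2OC2(C)C)CC1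
A6 | alternative 3 | (S)-configured tertiary alkynol: 6-[2,4-bis(triisopropylsilyloxy)phenyl]-1-[(2S)-3,3-dimethyloxiran-2-yl]-3-methylhex-5-yn-3-ol | CC(C)[Si](Oc1ccc(C#CCC[C@](C)(O)CC[C@@H]2OC2(C)C)c(O[Si](C(C)C)(C(C)C)C(C)C)c1)(C(C)C)C(C)C
A7 | alternative 3 | [5-bromo-4-iodo-2-(3-methylbut-2-en-1-yl)phenoxy]tri(propan-2-yl)silane | CC(C)=CCc1cc(I)c(Br)cc1O[Si](C(C)C)(C(C)C)C(C)C
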